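## Structural features

The target is a spiro[5.5]undecane of the chamigrane type: ring A is a cross-conjugated cyclohexadienone, ring B a saturated halogenated cyclohexane, and the two share one quaternary carbon. In ring A the spiro carbon lies between a gem-dimethyl carbon and the carbon that carries the exocyclic methylene; the carbonyl follows that carbon and is conjugated to the ring C=C, which ends at the gem-dimethyl carbon. Going round ring B from the spiro carbon the atoms are CH(OAc), CH2, C(CH3)Cl, CHBr, CH2. All four stereocentres lie in ring B: the spiro carbon (R) is adjacent to the acetoxy carbon (S), and the chlorine-bearing carbon (R) is adjacent to the bromine-bearing carbon (R). Acetoxy, chlorine and the methylene-bearing branch of ring A lie on one face of ring B; bromine, the ring B methyl and the gem-dimethyl branch lie on the other. Fragile groups are the α-methylene dienone (a doubly activated Michael acceptor), the tertiary chloride beside a secondary bromide (elimination, halonium scrambling) and the acetate (hydrolysis, acyl transfer). The real difficulty is the quaternary spiro stereocentre, wedged between a quaternary carbon, a carbinol carbon and an sp2 carbon, and the relay of its configuration to three further centres. The key step exploits the 1,4-dioxygen relation acetoxy carbon (ring B) – spiro carbon – methylene-bearing carbon (ring A) – carbonyl carbon (ring A), which is the retron of an alkoxycyclopropyl ketone; ring B, with oxygen on one carbon and the halogens on a former alkene across the ring, has the pattern of a 2,5-dihydroanisole.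

## Logic of the disconnections

**22 to 18.** The exocyclic C=CH2 bond is cut first, through 21 and 20. It is the most reactive group and should be made last. In 18 the only enolisable position is the α′ CH2, because the γ carbon is quaternary, so the one-carbon unit can only enter where it is needed. The forward steps must enolise without strong base, since acetate, bromide and tertiary chloride are present.

**18 to 16.** The ring A C=C is removed to give 17, and the carbonyl of 17 is masked as the dioxolane 16. Only one α-carbon of 17 has a β-hydrogen, which fixes the site of dehydrogenation. The mask is needed further back, where ring A and ring B each carry a ketone.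

**16 to 14.** The acyl C–O bond, then the C–Br and C–Cl bonds, are cut, leading through 15 to the homoallylic alcohol 14. Both halogen-bearing stereocentres then derive from one alkene and are controlled by the neighbouring hydroxyl. The forward step must place chlorine on the tertiary carbon, cis to the oxygen, and bromine anti to it.

**14 to 12.** The carbinol C–H bond is cut to give ketone 13, and the ketal is removed to give diketone 12. The only stereocentre left is the spiro carbon. The forward steps must distinguish a neopentylic ring B ketone from an unhindered ring A ketone (by sterics), and must choose one face of the ring B carbonyl (by reagent control).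

**12 to 11.** The ring A α-carbon is reconnected to the ring B carbonyl carbon, with the latter as a methyl ketal carbon, giving the methoxycyclopropyl ketone 11. The ring A carbonyl is deliberately kept as the acceptor for the forward opening. If it were reduced first, a plain methoxycyclopropane would remain, and this opens only in acid strong enough to move the ring B alkene into conjugation. Push–pull opening needs only cold dilute acid.

**11 to 10.** Both cyclopropane bonds at the carbenoid carbon are cut, the one to the spiro carbon and the one to the methoxy carbon. Two rings and three stereocentres disappear and the achiral diazoketone 10 is left. The forward step must select one enantiotopic face of a tetrasubstituted enol ether.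

**10 to 6.** The diazo group is removed to give methyl ketone 8, the oxidation level is adjusted to alcohol 7, and the diene is traced to the anisole 6 by a Birch transform. This places the enol ether and the ring B alkene exactly where oxygen and halogens are needed. The side-chain oxygen must pass the dissolving-metal step as an alcohol.

**6 to 1 and 2.** The secondary C–O bond is cut (Markovnikov hydration of 5), then one C–CH3 bond of the quaternary benzylic carbon (methylation of 4), then the aryl–carbon bond (addition of 3, made from 1, to 2). Two commercial compounds remain.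

## Other disconnections considered

**Alternative 1:** The cut is the ring A bond between the gem-dimethyl carbon and its CH2 neighbour. In the forward sense Fe(acac)3 (trivalent iron) with PhSiH3 would transfer a hydrogen atom to the isopropenyl group of the ring B acetate A2, which carries isopropenyl and 2-oxobut-3-enyl groups on the future spiro carbon. The tertiary radical would add 6-endo to the terminal carbon of the vinyl ketone and give A1.

- In its favour: the bond formed is not the congested one, radical conjugate addition tolerates crowding and esters, and ring A arrives as a ketone without any protection.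
- A1 is the same compound as 17, so both plans share the last three steps.
- On protecting-group and redox economy in ring A this alternative is the better plan; the chosen route needs steps 9 and 13 only to mask and unmask that carbonyl.
- Against it: the key step creates no stereocentre. A2 must already hold all four, including the quaternary carbon with four different carbon substituents next to the acetoxy carbon. The problem that the carbenoid step solves is moved into the synthesis of A2, on a ring whose halogens are prone to elimination.
- Mechanistically it is a stepwise radical chain, with loss of bromine by halogen abstraction and plain reduction of the isopropenyl group as side paths. The chosen step is a catalyst-controlled two-bond addition.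
- In steps, the cyclisation is as short as steps 7 and 8 together, but the way to A2 is likely to be longer than the thirteen steps to 17.

**Alternative 2:** The cut removes the bond from the spiro carbon to its ring B CH2 neighbour and, for a time, a bond from the ring A α-carbon to a methylidene-bearing carbon. In the forward sense irradiation of enone A4 with propa-1,2-diene A5 would give the cis-fused head-to-head cyclobutane A3.

- In its favour: one intermolecular step from an achiral, quickly made enone forms the quaternary carbon next to the gem-dimethyl carbon. A3 already holds the ring A ketone and a masked formyl group for the acetoxy carbon.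
- Up to the key step this alternative is the better plan: it needs no Birch reduction and no diazo compound.
- Both plans are equal in using a strained ring as a temporary device that is opened again.
- Against it: A3 would be racemic unless a chiral Lewis acid or an auxiliary is added, and such control is less developed for A5 than for copper carbenoids. Head-to-head regiochemistry at a β-carbon flanked by a quaternary carbon is not assured.
- The four-membered ring must then be opened at the bond between the α-carbon and the methylidene-bearing carbon, classically after oxidative cleavage of the methylidene group and by a retro-Claisen reaction. That removes the methylidene carbon, so it is not the exocyclic methylene of the target.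
- After the opening ring B still lacks two ring carbons, its methyl group and three stereocentres. In the chosen plan every ring B carbon and the alkene for halogenation are present directly after step 8, so the alternative is longer overall.

**Alternative 3:** The cut is the bond between the spiro carbon and the gem-dimethyl carbon. In the forward sense heating the enantioenriched dihydropyran A7 would cause a Claisen rearrangement: the ring-fusion enol ether and the 2-methylprop-1-enyl group join, the C–O bond breaks, and A6 results with carbocyclic ring A and the ring B ketone.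

- In its favour: the concerted [3,3] shift transfers the configuration of the pyran stereocentre to the spiro carbon without a catalyst, and it forms the bond between two fully substituted carbons, for which sigmatropic shifts are well suited.
- Ring B of A6 is identical with that of 12, so the chemistry of steps 10 to 12 applies. Ring A already has its C=C in the right place and no second ketone, so ketal steps and dehydrogenation fall away.
- On certainty of stereochemical transfer and on step count after the key step this alternative is the better plan.
- Against it: the stereocentre of A7 needs its own asymmetric synthesis. The alkenyl group cannot pass a dissolving-metal reduction (allylic C–O cleavage), so it must be built onto an acid- and air-sensitive dihydroaromatic.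
- The thermal step risks aromatisation and [1,3] shifts at a fully substituted terminus.
- The ring A oxygen must come from a late allylic C–H oxidation beside bromide, chloride and acetate, and the ring A alkene must survive the bromochlorination. The chosen plan brings the ring A oxygen in with the carbenoid carbon and sets the configuration catalytically from an achiral precursor.

Key step: step 7

Assumption: the (S,S)-bis(oxazoline) is taken as the ligand antipode that leads to 11. The sense of induction cannot be assigned with confidence beforehand for this substrate; if it is the opposite, the (R,R)-ligand replaces it and nothing else changes.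

## Route

Step 1
Reactants: 1 1-bromo-2-methoxy-4-methylbenzene; 2 hex-5-en-2-one
Product: 4 2-(2-methoxy-4-methylphenyl)hex-5-en-2-ol (racemic), via (2-methoxy-4-methylphenyl)lithium 3 (not isolated)
Conditions: n-BuLi, THF, −78 °C; then 2, −78 → 0 °C; H2O
Reagents that add atoms: none
Why: Bromine–lithium exchange followed by 1,2-addition of the aryllithium to the methyl ketone; the low temperature limits enolisation of 2, and the new stereocentre is removed in step 2.

Step 2
Reactants: 4 2-(2-methoxy-4-methylphenyl)hex-5-en-2-ol
Product: 5 2-methoxy-4-methyl-1-(2-methylhex-5-en-2-yl)benzene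
Conditions: Me3Al (3 equiv), CH2Cl2, −78 → 25 °C; H2O
Reagents that add atoms: trimethylaluminium, C[Al](C)C
Why: Deoxygenative methylation of a tertiary benzylic alcohol: the aluminium alkoxide ionises to a cation stabilised by the o-methoxy-p-methyl arene and a methyl group is transferred from aluminium; the low temperature and excess reagent disfavour elimination.

Step 3
Reactants: 5 2-methoxy-4-methyl-1-(2-methylhex-5-en-2-yl)benzene
Product: 6 5-(2-methoxy-4-methylphenyl)-5-methylhexan-2-ol (racemic)
Conditions: Co(acac)2 (divalent cobalt, 20 mol %), PhSiH3, O2 (1 atm), THF, 25 °C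
Reagents that add atoms: dioxygen, O=O
Why: Mukaiyama hydration (hydrogen-atom transfer to the terminal alkene, capture of the secondary radical by O2, reduction of the peroxide) gives the Markovnikov alcohol directly, so the side-chain oxygen enters at an oxidation level that survives step 4; the carbinol stereocentre is removed in step 5.

Step 4
Reactants: 6 5-(2-methoxy-4-methylphenyl)-5-methylhexan-2-ol
Product: 7 5-(2-methoxy-4-methylcyclohexa-1,4-dien-1-yl)-5-methylhexan-2-ol (racemic)
Conditions: Li, NH3(l), THF, t-BuOH, −78 → −33 °C; then NH4Cl(s)
Reagents that add atoms: none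
Why: Birch reduction; protonation occurs at the two unsubstituted positions para to each other, so the methoxy group and both alkyl groups stay on sp2 carbons and the 2,5-dihydroanisole pattern results; the side-chain alkoxide is inert.

Step 5
Reactants: 7 5-(2-methoxy-4-methylcyclohexa-1,4-dien-1-yl)-5-methylhexan-2-ol
Product: 8 5-(2-methoxy-4-methylcyclohexa-1,4-dien-1-yl)-5-methylhexan-2-one
Conditions: SO3·pyridine, DMSO, i-Pr2NEt, CH2Cl2, 0 °C; aq. NaHCO3
Reagents that add atoms: none
Why: Parikh–Doering oxidation runs in the presence of base throughout, so the acid-labile enol ether and the oxidation-prone 1,4-diene are not touched.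

Step 6
Reactants: 8 5-(2-methoxy-4-methylcyclohexa-1,4-dien-1-yl)-5-methylhexan-2-one
Product: 10 1-diazo-5-(2-methoxy-4-methylcyclohexa-1,4-dien-1-yl)-5-methylhexan-2-one, via trifluoroacetyl diketone 9 (not isolated)
Conditions: LiN(SiMe3)2, THF, −78 °C; CF3CO2CH2CF3; then 4-acetamidobenzenesulfonyl azide, Et3N, H2O, MeCN, 25 °C
Reagents that add atoms: 4-acetamidobenzenesulfonyl azide, CC(=O)Nc1ccc(cc1)S(=O)(=O)N=[N+]=[N-]
Why: Detrifluoroacetylative diazo transfer (a Regitz-type transfer to an activated 1,3-diketone): kinetic deprotonation occurs at the methyl group, the trifluoroacetyl group activates that carbon and leaves on the sulfonamide; this avoids diazomethane.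

Step 7
Reactants: 10 1-diazo-5-(2-methoxy-4-methylcyclohexa-1,4-dien-1-yl)-5-methylhexan-2-one
Product: 11 (1S,6S,7S)-7-methoxy-2,2,9-trimethyltricyclo[5.4.0.0^1,6]undec-9-en-5-one
Conditions: [Cu(MeCN)4]PF6 (monovalent copper, 5 mol %), 2,2'-(propane-2,2-diyl)bis[(4S)-4-tert-butyl-4,5-dihydrooxazole] (6 mol %), CH2Cl2, 25 °C, slow addition of 10
Reagents that add atoms: none
Why: Loss of N2 from 10 at the cationic copper centre gives an electrophilic keto-carbenoid, which is captured by the electron-rich enol ether; bonding starts at the nucleophilic β-carbon of the enol ether (the future spiro carbon) and the developing oxocarbenium ion collapses onto the carbenoid carbon, an asynchronous [2+1] addition. The closest known reaction type is the copper-catalysed intramolecular cyclopropanation of enol ethers and silyl enol ethers by terminal diazoketones to give bicyclo[4.1.0]heptan-2-ones. Ring A closes in the 6-exo mode (the tether ends on the attacked alkene carbon and the methoxy carbon stays outside the new six-membered ring); the cyclopropane closes in the [2+1] event itself, as a 3-exo collapse, cis-fused to both six-membered rings. The relative configuration of the three new stereocentres (spiro carbon, methoxy carbon, carbenoid carbon) is fixed by suprafacial addition and by the short tether, which can span only one face at a time; the absolute configuration is set by the C2-symmetric ligand, which must tell apart the two enantiotopic faces of the achiral diene. Chemoselectivity rests on the substrate: the trisubstituted ring alkene is out of reach of the tether, allylic C–H insertion would need a seven-membered transition state, and the gem-dimethyl group favours the folded chain (Thorpe–Ingold effect). Slow addition keeps the concentration of 10 low and should suppress carbene dimerisation.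

Step 8
Reactants: 11 (1S,6S,7S)-7-methoxy-2,2,9-trimethyltricyclo[5.4.0.0^1,6]undec-9-en-5-one
Product: 12 (6S)-3,11,11-trimethylspiro[5.5]undec-3-ene-1,8-dione
Conditions: aq. HCl (0.5 M), THF, 0 °C; aq. NaHCO3
Reagents that add atoms: water, O
Why: Donor–acceptor cyclopropane opening: protonation of the ring A carbonyl triggers push–pull cleavage of the bond between the methoxy carbon and the carbonyl-bearing carbon, the oxocarbenium ion is hydrolysed to the ring B ketone and the enol becomes the ring A CH2; no bond to the spiro carbon breaks, and cold dilute acid should leave the β,γ-alkene of ring B in place.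

Step 9
Reactants: 12 (6S)-3,11,11-trimethylspiro[5.5]undec-3-ene-1,8-dione
Product: 13 (7S)-10,13,13-trimethyl-1,4-dioxadispiro[4.1.5^7.3^5]pentadec-10-en-8-one
Conditions: Me3SiOCH2CH2OSiMe3 (1.1 equiv), Me3SiOTf (5 mol %), CH2Cl2, −78 °C; pyridine
Reagents that add atoms: 1,2-bis(trimethylsilyloxy)ethane, C[Si](C)(C)OCCO[Si](C)(C)C
Why: Aprotic ketalisation at low temperature; the ring A carbonyl lies between two CH2 groups whereas the ring B carbonyl is neopentylic, so only the former should react, and these conditions do not shift β,γ-double bonds.

Step 10
Reactants: 13 (7S)-10,13,13-trimethyl-1,4-dioxadispiro[4.1.5^7.3^5]pentadec-10-en-8-one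
Product: 14 (7S,8S)-10,13,13-trimethyl-1,4-dioxadispiro[4.1.5^7.3^5]pentadec-10-en-8-ol
Conditions: (R)-2-methyl-CBS-oxazaborolidine (20 mol %), catecholborane, toluene, −78 → −40 °C; then MeOH, H2O
Reagents that add atoms: none
Why: Corey–Bakshi–Shibata reduction: the ketone binds boron with the quaternary spiro carbon as the large group, and the (R)-catalyst delivers hydride to the face that gives the S carbinol, with hydroxyl cis to the ring A CH2 branch and trans to the gem-dimethyl branch; the substrate's own bias (axial attack opposite the axial CH2 branch when the gem-dimethyl carbon is equatorial on ring B) is expected to point the same way.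

Step 11
Reactants: 14 (7S,8S)-10,13,13-trimethyl-1,4-dioxadispiro[4.1.5^7.3^5]pentadec-10-en-8-ol
Product: 15 (7R,8S,10R,11R)-11-bromo-10-chloro-10,13,13-trimethyl-1,4-dioxadispiro[4.1.5^7.3^5]pentadecan-8-ol
Conditions: NBS, ClTi(OiPr)3 (tetravalent titanium), hexanes/CH2Cl2, −20 → 0 °C; aq. NaHCO3
Reagents that add atoms: N-bromosuccinimide, O=C1CCC(=O)N1Br; chlorotitanium triisopropoxide, CC(C)O[Ti](Cl)(OC(C)C)OC(C)C
Why: Titanium-alkoxide-directed bromochlorination of a homoallylic alcohol: the hydroxyl is bound as a chlorotitanium alkoxide, the bromonium ion that reacts is the one on the face away from oxygen, and chloride passes from titanium to the tertiary carbon through a six-membered array, so chlorine ends cis to oxygen and bromine anti to chlorine on the secondary carbon; Markovnikov opening and the tether act in the same direction, and both new stereocentres are relayed from the carbinol carbon.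

Step 12
Reactants: 15 (7R,8S,10R,11R)-11-bromo-10-chloro-10,13,13-trimethyl-1,4-dioxadispiro[4.1.5^7.3^5]pentadecan-8-ol
Product: 16 (7R,8S,10R,11R)-11-bromo-10-chloro-10,13,13-trimethyl-1,4-dioxadispiro[4.1.5^7.3^5]pentadecan-8-yl acetate
Conditions: Ac2O, DMAP (cat.), Et3N, CH2Cl2, 25 °C
Reagents that add atoms: acetic anhydride, CC(=O)OC(C)=O
Why: Nucleophilic-catalysed acylation through the N-acetylpyridinium ion overcomes the hindrance of the neopentylic alcohol; the amine bases are too weak to eliminate HBr or HCl, and the carbinol configuration is retained.

Step 13
Reactants: 16 (7R,8S,10R,11R)-11-bromo-10-chloro-10,13,13-trimethyl-1,4-dioxadispiro[4.1.5^7.3^5]pentadecan-8-yl acetate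
Product: 17 (1S,3R,4R,6R)-4-bromo-3-chloro-3,7,7-trimethyl-10-oxospiro[5.5]undecan-1-yl acetate
Conditions: aq. HCl (1 M), THF, 25 °C
Reagents that add atoms: water, O
Why: Acid hydrolysis of an unhindered cyclohexanone dioxolane; the secondary acetate and the inductively deactivated tertiary chloride should tolerate dilute acid at ambient temperature.

Step 14
Reactants: 17 (1S,3R,4R,6R)-4-bromo-3-chloro-3,7,7-trimethyl-10-oxospiro[5.5]undecan-1-yl acetate
Product: 18 (1S,3R,4R,6R)-4-bromo-3-chloro-3,7,7-trimethyl-10-oxospiro[5.5]undec-8-en-1-yl acetate
Conditions: IBX, 4-methoxypyridine N-oxide, DMSO, 25 → 40 °C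
Reagents that add atoms: none
Why: IBX dehydrogenation of a ketone through its enol; only the CH2–CH2 side has a β-hydrogen, because the other α-carbon is attached to the quaternary spiro carbon, so the C=C can only form towards the gem-dimethyl carbon, and the N-oxide complex allows a temperature at which acetate and halides persist.

Step 15
Reactants: 18 (1S,3R,4R,6R)-4-bromo-3-chloro-3,7,7-trimethyl-10-oxospiro[5.5]undec-8-en-1-yl acetate
Product: 20 (1S,3R,4R,6S)-4-bromo-3-chloro-11-[(dimethylamino)methyl]-3,7,7-trimethyl-10-oxospiro[5.5]undec-8-en-1-yl acetate (both C11 epimers), via silyl dienol ether 19 (not isolated)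
Conditions: Me3SiOTf, Et3N, CH2Cl2, 0 °C; then Me2N=CH2+ I−, 25 °C; aq. NaHCO3
Reagents that add atoms: N,N-dimethylmethyleneiminium iodide, C=[N+](C)C.[I-]
Why: Soft enolisation can only occur at the α′ CH2 (the γ carbon is quaternary) and gives the cross-conjugated 2-silyloxy diene, which undergoes a Mannich reaction with the iminium salt; no strong base is present, so acyl transfer from the cis acetate and elimination of halide are avoided, and the new stereocentre becomes sp2 in step 16.

Step 16
Reactants: 20 (1S,3R,4R,6S)-4-bromo-3-chloro-11-[(dimethylamino)methyl]-3,7,7-trimethyl-10-oxospiro[5.5]undec-8-en-1-yl acetate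
Product: 22 (1S,3R,4R,6R)-4-bromo-3-chloro-3,7,7-trimethyl-11-methylidene-10-oxospiro[5.5]undec-8-en-1-yl acetate, via trimethylammonium iodide 21 (not isolated)
Conditions: MeI, CH2Cl2, 25 °C; then aq. NaHCO3, 25 °C
Reagents that add atoms: none
Why: Quaternisation of the Mannich base and E1cB loss of trimethylamine give the exocyclic enone under mildly basic conditions that leave the four stereocentres, the acetate and the halides alone.

## Compound list

1 | 1-bromo-2-methoxy-4-methylbenzene | COc1cc(C)ccc1Br | starting material
2 | hex-5-en-2-one | CC(=O)CCC=C | starting material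
3 | (2-methoxy-4-methylphenyl)lithium | [Li]c1ccc(C)cc1OC | intermediate
4 | 2-(2-methoxy-4-methylphenyl)hex-5-en-2-ol (racemic) | COc1cc(C)ccc1C(C)(O)CCC=C | intermediate
5 | 2-methoxy-4-methyl-1-(2-methylhex-5-en-2-yl)benzene | COc1cc(C)ccc1C(C)(C)CCC=C | intermediate
6 | 5-(2-methoxy-4-methylphenyl)-5-methylhexan-2-ol (racemic) | COc1cc(C)ccc1C(C)(C)CCC(C)O | intermediate
7 | 5-(2-methoxy-4-methylcyclohexa-1,4-dien-1-yl)-5-methylhexan-2-ol (racemic) | COC1=C(C(C)(C)CCC(C)O)CC=C(C)C1 | intermediate
8 | 5-(2-methoxy-4-methylcyclohexa-1,4-dien-1-yl)-5-methylhexan-2-one | COC1=C(C(C)(C)CCC(C)=O)CC=C(C)C1 | intermediate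
9 | 1,1,1-trifluoro-7-(2-methoxy-4-methylcyclohexa-1,4-dien-1-yl)-7-methyloctane-2,4-dione | COC1=C(C(C)(C)CCC(=O)CC(=O)C(F)(F)F)CC=C(C)C1 | intermediate
10 | 1-diazo-5-(2-methoxy-4-methylcyclohexa-1,4-dien-1-yl)-5-methylhexan-2-one | COC1=C(C(C)(C)CCC(=O)C=[N+]=[N-])CC=C(C)C1 | intermediate
11 | (1S,6S,7S)-7-methoxy-2,2,9-trimethyltricyclo[5.4.0.0^1,6]undec-9-en-5-one | CO[C@]12CC(C)=CC[C@@]1(C(C)(C)CCC3=O)[C@@H]23 | intermediate
12 | (6S)-3,11,11-trimethylspiro[5.5]undec-3-ene-1,8-dione | O=C1CC(C)=CC[C@@]12CC(=O)CCC2(C)C | intermediate
13 | (7S)-10,13,13-trimethyl-1,4-dioxadispiro[4.1.5^7.3^5]pentadec-10-en-8-one | O=C1CC(C)=CC[C@@]12CC3(OCCO3)CCC2(C)C | intermediate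
14 | (7S,8S)-10,13,13-trimethyl-1,4-dioxadispiro[4.1.5^7.3^5]pentadec-10-en-8-ol | O[C@H]1CC(C)=CC[C@@]12CC3(OCCO3)CCC2(C)C | intermediate
15 | (7R,8S,10R,11R)-11-bromo-10-chloro-10,13,13-trimethyl-1,4-dioxadispiro[4.1.5^7.3^5]pentadecan-8-ol | CC1(C)CCC2(OCCO2)C[C@@]13C[C@@H](Br)[C@](C)(Cl)C[C@@H]3O | intermediate
16 | (7R,8S,10R,11R)-11-bromo-10-chloro-10,13,13-trimethyl-1,4-dioxadispiro[4.1.5^7.3^5]pentadecan-8-yl acetate | CC1(C)CCC2(OCCO2)C[C@@]13C[C@@H](Br)[C@](C)(Cl)C[C@@H]3OC(C)=O | intermediate
17 | (1S,3R,4R,6R)-4-bromo-3-chloro-3,7,7-trimethyl-10-oxospiro[5.5]undecan-1-yl acetate | CC1(C)CCC(=O)C[C@@]12C[C@@H](Br)[C@](C)(Cl)C[C@@H]2OC(C)=O | intermediate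
18 | (1S,3R,4R,6R)-4-bromo-3-chloro-3,7,7-trimethyl-10-oxospiro[5.5]undec-8-en-1-yl acetate | CC1(C)C=CC(=O)C[C@@]12C[C@@H](Br)[C@](C)(Cl)C[C@@H]2OC(C)=O | intermediate
19 | trimethylsilyl dienol ether of 18: 4-bromo-3-chloro-3,7,7-trimethyl-10-(trimethylsilyloxy)spiro[5.5]undeca-8,10-dien-1-yl acetate, ring B as in 18 | CC1(C)C=CC(O[Si](C)(C)C)=C[C@@]12C[C@@H](Br)[C@](C)(Cl)C[C@@H]2OC(C)=O | intermediate
20 | (1S,3R,4R,6S)-4-bromo-3-chloro-11-[(dimethylamino)methyl]-3,7,7-trimethyl-10-oxospiro[5.5]undec-8-en-1-yl acetate (both C11 epimers) | CC1(C)C=CC(=O)C(CN(C)C)[C@@]12C[C@@H](Br)[C@](C)(Cl)C[C@@H]2OC(C)=O | intermediate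
21 | N-methyl quaternary ammonium iodide of 20 (trimethylammoniomethyl group at C11, ring B as in 18) | CC1(C)C=CC(=O)C(C[N+](C)(C)C)[C@@]12C[C@@H](Br)[C@](C)(Cl)C[C@@H]2OC(C)=O.[I-] | intermediate
22 | (1S,3R,4R,6R)-4-bromo-3-chloro-3,7,7-trimethyl-11-methylidene-10-oxospiro[5.5]undec-8-en-1-yl acetate | C=C1C(=O)C=CC(C)(C)[C@]12C[C@@H](Br)[C@](C)(Cl)C[C@@H]2OC(C)=O | target

## Step count and least certain steps

Total: 16 steps. Longest linear sequence: 16 steps (from 1 or 2 to 22).

**Step 7 (key step).** What may go wrong: poor discrimination of the enantiotopic faces by the ligand, and slow addition to the hindered tetrasubstituted enol ether with carbene dimerisation taking over. A simple acceptor carbenoid is held less tightly in the chiral pocket than an acceptor/acceptor one.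

Fallback, from 8 back to 12:
- The kinetic enolate of 8 (LiN(SiMe3)2, THF, −78 °C) is sulfonylated with benzenesulfonyl fluoride to the β-keto sulfone 5-(2-methoxy-4-methylcyclohexa-1,4-dien-1-yl)-5-methyl-1-(phenylsulfonyl)hexan-2-one F1.
- Diazo transfer (4-acetamidobenzenesulfonyl azide, Et3N, MeCN) gives 1-diazo-5-(2-methoxy-4-methylcyclohexa-1,4-dien-1-yl)-5-methyl-1-(phenylsulfonyl)hexan-2-one F2.
- Cyclopropanation with whichever ligand antipode leads to the drawn enantiomer (both to be tried), otherwise under the conditions of step 7, should give 7-methoxy-2,2,9-trimethyl-6-(phenylsulfonyl)tricyclo[5.4.0.0^1,6]undec-9-en-5-one F3; α-diazo-β-keto sulfones respond more strongly to bis(oxazoline) control.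
- Cold dilute acid opens it to 3,11,11-trimethyl-7-(phenylsulfonyl)spiro[5.5]undec-3-ene-1,8-dione F4.
- SmI2 (divalent samarium, THF/MeOH, −78 °C) removes the sulfonyl group and gives 12.

**Step 11.** What may go wrong: loss of facial control if chloride attacks without the titanium tether, anti-Markovnikov opening, or capture of the bromonium ion by the free hydroxyl (bromoetherification). The tethered delivery may have to pass through a ring B conformer in which the gem-dimethyl carbon is axial.

Fallback, from 14 back to 16:
- Hydroxyl-directed epoxidation (VO(acac)2, tetravalent vanadium, t-BuOOH, CH2Cl2) gives the cis-epoxy alcohol 10,11-epoxy-10,13,13-trimethyl-1,4-dioxadispiro[4.1.5^7.3^5]pentadecan-8-ol F5.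
- Acetylation (Ac2O, DMAP) gives its acetate 10,11-epoxy-10,13,13-trimethyl-1,4-dioxadispiro[4.1.5^7.3^5]pentadecan-8-yl acetate F6.
- Li2NiBr4 (divalent nickel, THF) opens the epoxide at the secondary carbon with inversion to the bromohydrin 11-bromo-10-hydroxy-10,13,13-trimethyl-1,4-dioxadispiro[4.1.5^7.3^5]pentadecan-8-yl acetate F7.
- SOCl2 (CH2Cl2, −20 °C) replaces the tertiary hydroxyl by chlorine with retention through the bromonium ion formed by the anti bromine, giving 16.

**Step 10.** What may go wrong: poor facial selectivity if the conformational bias of the ring B ketone opposes the catalyst, or slow reduction of the neopentylic carbonyl with hydroboration of the alkene as a side path.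

Fallback, from 13 back to 14: dissolving-metal reduction (Li, NH3(l), THF, then NH4Cl) is thermodynamically controlled and gives the equatorial alcohol. This corresponds to 14 as long as the gem-dimethyl carbon prefers the equatorial position on ring B. The fallback makes no new compound (F0); the minor epimer could be returned to 13 by oxidation.

**Step 8.** What may go wrong: acid-catalysed migration of the ring B alkene into conjugation with the new ketone, or aldol reaction between the two carbonyls.

Fallback, from 11 back to 13: the migration is accepted and then repaired.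
- Opening of 11 with warmer acid gives the conjugated isomer 3,11,11-trimethylspiro[5.5]undec-2-ene-1,8-dione F8.
- Ketalisation as in step 9 gives 10,13,13-trimethyl-1,4-dioxadispiro[4.1.5^7.3^5]pentadec-9-en-8-one F9.
- γ-Deprotonation with LiN(i-Pr)2 (THF, −78 °C) and kinetic α-protonation of the dienolate with acetic acid deconjugate the enone and give 13.

**Step 15.** What may go wrong: failure of C–C bond formation at the α′ carbon, which is neopentylic to the spiro centre, or silyl transfer to the acetate.

Fallback, from 18 back to 22:
- The silyl dienol ether 19 is treated with aqueous formaldehyde and Sc(OTf)3 (trivalent scandium) in THF, an aqueous Mukaiyama aldol reaction, to give 4-bromo-3-chloro-11-(hydroxymethyl)-3,7,7-trimethyl-10-oxospiro[5.5]undec-8-en-1-yl acetate F10.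
- Mesylation (MsCl, Et3N, CH2Cl2, 0 °C) gives 4-bromo-3-chloro-11-[(methylsulfonyloxy)methyl]-3,7,7-trimethyl-10-oxospiro[5.5]undec-8-en-1-yl acetate F11, which eliminates with DBU in the same flask to 22.

## Further compounds

F1 | step 7 | 5-(2-methoxy-4-methylcyclohexa-1,4-dien-1-yl)-5-methyl-1-(phenylsulfonyl)hexan-2-one | COC1=C(C(C)(C)CCC(=O)CS(=O)(=O)c2ccccc2)CC=C(C)C1
F2 | step 7 | 1-diazo-5-(2-methoxy-4-methylcyclohexa-1,4-dien-1-yl)-5-methyl-1-(phenylsulfonyl)hexan-2-one | COC1=C(C(C)(C)CCC(=O)C(=[N+]=[N-])S(=O)(=O)c2ccccc2)CC=C(C)C1
F3 | step 7 | 7-methoxy-2,2,9-trimethyl-6-(phenylsulfonyl)tricyclo[5.4.0.0^1,6]undec-9-en-5-one (ring carbons configured as in 11) | CO[C@]12CC(C)=CC[C@@]1(C(C)(C)CCC3=O)[C@@]23S(=O)(=O)c1ccccc1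
F4 | step 7 | 3,11,11-trimethyl-7-(phenylsulfonyl)spiro[5.5]undec-3-ene-1,8-dione (spiro carbon as in 12) | O=C1CC(C)=CC[C@@]12C(S(=O)(=O)c3ccccc3)C(=O)CCC2(C)C
F5 | step 11 | 10,11-epoxy-10,13,13-trimethyl-1,4-dioxadispiro[4.1.5^7.3^5]pentadecan-8-ol (oxirane oxygen cis to hydroxyl) | CC1(C)CCC2(OCCO2)C[C@@]13C[C@@H]4O[C@]4(C)C[C@@H]3O
F6 | step 11 | 10,11-epoxy-10,13,13-trimethyl-1,4-dioxadispiro[4.1.5^7.3^5]pentadecan-8-yl acetate | CC1(C)CCC2(OCCO2)C[C@@]13C[C@@H]4O[C@]4(C)C[C@@H]3OC(C)=O
F7 | step 11 | 11-bromo-10-hydroxy-10,13,13-trimethyl-1,4-dioxadispiro[4.1.5^7.3^5]pentadecan-8-yl acetate | CC1(C)CCC2(OCCO2)C[C@@]13C[C@@H](Br)[C@](C)(O)C[C@@H]3OC(C)=O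
F0 | step 10 | none | none
F8 | step 8 | 3,11,11-trimethylspiro[5.5]undec-2-ene-1,8-dione (spiro carbon as in 12) | O=C1C=C(C)CC[C@@]12CC(=O)CCC2(C)C
F9 | step 8 | 10,13,13-trimethyl-1,4-dioxadispiro[4.1.5^7.3^5]pentadec-9-en-8-one (spiro carbon as in 13) | O=C1C=C(C)CC[C@@]12CC3(OCCO3)CCC2(C)C
F10 | step 15 | 4-bromo-3-chloro-11-(hydroxymethyl)-3,7,7-trimethyl-10-oxospiro[5.5]undec-8-en-1-yl acetate (ring B as in 18) | CC1(C)C=CC(=O)C(CO)[C@@]12C[C@@H](Br)[C@](C)(Cl)C[C@@H]2OC(C)=O
F11 | step 15 | 4-bromo-3-chloro-11-[(methylsulfonyloxy)methyl]-3,7,7-trimethyl-10-oxospiro[5.5]undec-8-en-1-yl acetate (ring B as in 18) | CC1(C)C=CC(=O)C(COS(C)(=O)=O)[C@@]12C[C@@H](Br)[C@](C)(Cl)C[C@@H]2OC(C)=O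
A1 | alternative 1 | (1S,3R,4R,6R)-4-bromo-3-chloro-3,7,7-trimethyl-10-oxospiro[5.5]undecan-1-yl acetate | CC1(C)CCC(=O)C[C@@]12C[C@@H](Br)[C@](C)(Cl)C[C@@H]2OC(C)=O
A2 | alternative 1 | 5-bromo-4-chloro-4-methyl-2-(2-oxobut-3-en-1-yl)-2-(prop-1-en-2-yl)cyclohexyl acetate (configured as ring B of the target) | C=CC(=O)C[C@]1(C(C)=C)C[C@@H](Br)[C@](C)(Cl)C[C@@H]1OC(C)=O
A3 | alternative 2 | 6-(1,3-dioxolan-2-yl)-5,5-dimethyl-8-methylidenebicyclo[4.2.0]octan-2-one | C=C1C[C@]2(C3OCCO3)[C@H]1C(=O)CCC2(C)C
A4 | alternative 2 | 3-(1,3-dioxolan-2-yl)-4,4-dimethylcyclohex-2-en-1-one | O=C1C=C(C2OCCO2)C(C)(C)CC1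
A5 | alternative 2 | propa-1,2-diene | C=C=C
A6 | alternative 3 | 3,7,7-trimethylspiro[5.5]undeca-3,8-dien-1-one | CC1(C)C=CCC[C@@]12CC=C(C)CC2=O
A7 | alternative 3 | (2R)-7-methyl-2-(2-methylprop-1-en-1-yl)-3,4,5,8-tetrahydro-2H-chromene | CC(C)=C[C@H]1CCC2=C(O1)CC(C)=CC2
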